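## Retrosynthetic overview

1. The six-membered α-ketol ring is made last, by a 1,2-shift ring expansion (α-ketol rearrangement, five to six) of a cis-1,4-dihydroxycyclopent-2-ene-1-carbaldehyde. The shift creates C1=O and C6–OH and relays configuration to C6.
2. The hydroxy-aldehyde comes from OH-directed epoxidation and hydrolysis of a methoxymethylidene diene, made by Wittig reaction of (R)-4-alkyl-4-hydroxycyclopent-2-enone.
3. That enone comes from MnO2 oxidation of the cis-diol formed by anti-selective Grignard addition of the C17 chain to (S)-4-silyloxycyclopent-2-enone, the source of absolute configuration.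
4. The (Z)-C17 bromide comes from Z-selective cross-metathesis of 11-bromoundec-1-ene with oct-1-ene; the C11 bromide comes from a copper-catalysed C5 + C6 Grignard coupling.
5. Ring order: the only ring is bought as a cyclopentenone and enlarged to the cyclohexenone in the final step.

Assumption: (S)-4-(tert-butyldimethylsilyloxy)cyclopent-2-enone is used as the purchased silyl-protected form of (S)-4-hydroxycyclopent-2-enone, and DMDO is used as a titrated acetone solution.

## Route

Step 1
Reactants: 1 5-bromopent-1-ene; 2 1,6-dibromohexane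
Product: 4 11-bromoundec-1-ene, via pent-4-enylmagnesium bromide 3 (not isolated)
Conditions: 1, Mg, THF, 40 °C; then 2 (3 equiv), Li2CuCl4 (3 mol %), THF, −10 → 23 °C
Reagents that add atoms: none
Why: Copper-catalysed sp3–sp3 Grignard cross-coupling (Kochi type) at one C–Br of the dibromide, with the excess of 2 suppressing double coupling; no stereocentre is formed.

Step 2
Reactants: 4 11-bromoundec-1-ene; 5 oct-1-ene
Product: 6 (Z)-1-bromoheptadec-10-ene
Conditions: 5 (4 equiv), Ru catalyst C35H47N3O4Ru [cyclometalated N-adamantyl-N′-(2,6-diisopropylphenyl)imidazolin-2-ylidene, κ2-nitrate, 2-isopropoxybenzylidene] (2 mol %), THF, 35 °C, static vacuum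
Reagents that add atoms: none
Why: Z-selective olefin cross-metathesis; the cyclometalated Ru catalyst forces syn-substituted ruthenacyclobutanes, so two terminal alkenes give the cis internal alkene (typically ≥ 90 % Z) with loss of ethene, and the primary bromide is inert.

Step 3
Reactants: 6 (Z)-1-bromoheptadec-10-ene; 7 (S)-4-(tert-butyldimethylsilyloxy)cyclopent-2-en-1-one
Product: 10 (1R,4S)-1-[(Z)-heptadec-10-enyl]cyclopent-2-ene-1,4-diol, via (Z)-heptadec-10-enylmagnesium bromide 8 (not isolated), via silyl ether adduct 9 (not isolated)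
Conditions: 6, Mg, THF, 45 °C; add to 7, THF, −78 °C; H2O quench, extract; crude 9, Bu4NF (1.5 equiv), THF, 0 → 23 °C
Reagents that add atoms: none
Why: Grignard 1,2-addition to the enone carbonyl anti to the silyloxy group (substrate control, typically ≥ 10:1) sets the tertiary carbinol as (R) with OH cis to the silyl ether, and fluoride desilylation follows; the minor trans-diol is removed by chromatography.

Step 4
Reactants: 10 (1R,4S)-1-[(Z)-heptadec-10-enyl]cyclopent-2-ene-1,4-diol
Product: 11 (R)-4-[(Z)-heptadec-10-enyl]-4-hydroxycyclopent-2-en-1-one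
Conditions: MnO2 (15 equiv), CH2Cl2, 23 °C
Reagents that add atoms: none
Why: Chemoselective MnO2 oxidation of the secondary allylic alcohol; the tertiary carbinol and the isolated Z-alkene are untouched, and the quaternary (R) centre is now the only stereocentre.

Step 5
Reactants: 11 (R)-4-[(Z)-heptadec-10-enyl]-4-hydroxycyclopent-2-en-1-one
Product: 14 (R)-1-[(Z)-heptadec-10-enyl]-4-(methoxymethylidene)cyclopent-2-en-1-ol, via trimethylsilyl ether 12 (not isolated), via silylated dienol ether 13 (not isolated)
Conditions: 1-(trimethylsilyl)imidazole (1.3 equiv), THF, 23 °C; then MeOCH2PPh3Cl/KN(SiMe3)2 (3 equiv), THF, −78 → 0 °C; then K2CO3 (cat.), MeOH, 23 °C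
Reagents that add atoms: (methoxymethyl)triphenylphosphonium chloride, COC[P+](c1ccccc1)(c1ccccc1)c1ccccc1.[Cl-]
Why: Wittig methoxymethylenation of the enone carbonyl; transient O-silylation prevents alkoxide formation and so retro-aldol opening (racemisation) of the β-hydroxy ketone, and methanolysis returns the free tertiary alcohol; no new stereocentre (the enol ether E/Z mixture converges in step 6).

Step 6
Reactants: 14 (R)-1-[(Z)-heptadec-10-enyl]-4-(methoxymethylidene)cyclopent-2-en-1-ol
Product: 16 (1S,4R)-4-[(Z)-heptadec-10-enyl]-1,4-dihydroxycyclopent-2-ene-1-carbaldehyde, via methoxy spiro-epoxide 15 (not isolated)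
Conditions: DMDO (1.05 equiv), acetone/CH2Cl2, −78 °C; then pH 7 aqueous buffer, 0 °C
Reagents that add atoms: dimethyldioxirane, CC1(C)OO1; water, O
Why: Rubottom-type enol ether oxidation; DMDO epoxidises the most electron-rich C=C on the face cis to the tertiary OH (hydrogen-bond direction, and anti to the alkyl chain), and hydrolysis of the labile epoxy acetal gives the α-hydroxy aldehyde with the new C1–OH cis to C4–OH (1S), the Z-alkene and ring alkene reacting far more slowly.

Step 7
Reactants: 16 (1S,4R)-4-[(Z)-heptadec-10-enyl]-1,4-dihydroxycyclopent-2-ene-1-carbaldehyde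
Product: 17 (4R,6S)-4-[(Z)-heptadec-10-enyl]-4,6-dihydroxycyclohex-2-en-1-one
Conditions: Al(OtBu)3 (20 mol %), toluene, 4 Å MS, 0 → 23 °C
Reagents that add atoms: none
Why: Proposed new method: chelate-controlled α-ketol (acyloin-type) ring expansion of a 1-formylcyclopent-2-en-1-ol — the aluminium alkoxide formed at the C1 hydroxyl binds the formyl oxygen in a five-membered cisoid chelate, and the ring CH2 (C5), standing perpendicular to that chelate plane, shifts suprafacially from C1 to the formyl carbon while C1–O–Al collapses to the ketone (driven by aldehyde → conjugated ketone and five → six ring; the sp3 carbon is expected to shift in preference to the alkenyl carbon C2 because only its shift develops the enone); because C5 can reach only one face of the chelated aldehyde, the (1S) centre is relayed into (6S), with 6-OH cis to 4-OH, and alkoxide exchange with fresh 16 turns the catalyst over; closest known reaction type: Lewis-acid α-ketol rearrangements (aluminium-alkoxide D-homoannulation of 17-hydroxy-20-keto steroids, acyloin rearrangement of α-hydroxy aldehydes), not yet shown for 1-formylcycloalk-2-en-1-ols or as a route to 6-hydroxycyclohex-2-enones.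

## Compound list

1 | 5-bromopent-1-ene | C=CCCCBr | starting material
2 | 1,6-dibromohexane | BrCCCCCCBr | starting material
3 | pent-4-enylmagnesium bromide | C=CCCC[Mg]Br | intermediate
4 | 11-bromoundec-1-ene | C=CCCCCCCCCCBr | intermediate
5 | oct-1-ene | C=CCCCCCC | starting material
6 | (Z)-1-bromoheptadec-10-ene | CCCCCC/C=C\CCCCCCCCCBr | intermediate
7 | (S)-4-(tert-butyldimethylsilyloxy)cyclopent-2-en-1-one | O=C1C=C[C@@H](O[Si](C)(C)C(C)(C)C)C1 | starting material
8 | (Z)-heptadec-10-enylmagnesium bromide | CCCCCC/C=C\CCCCCCCCC[Mg]Br | intermediate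
9 | (1R,4S)-4-(tert-butyldimethylsilyloxy)-1-[(Z)-heptadec-10-enyl]cyclopent-2-en-1-ol (OH cis to OSi) | CCCCCC/C=C\CCCCCCCCC[C@]1(O)C=C[C@@H](O[Si](C)(C)C(C)(C)C)C1 | intermediate
10 | (1R,4S)-1-[(Z)-heptadec-10-enyl]cyclopent-2-ene-1,4-diol (cis-diol) | CCCCCC/C=C\CCCCCCCCC[C@]1(O)C=C[C@@H](O)C1 | intermediate
11 | (R)-4-[(Z)-heptadec-10-enyl]-4-hydroxycyclopent-2-en-1-one | CCCCCC/C=C\CCCCCCCCC[C@]1(O)C=CC(=O)C1 | intermediate
12 | (R)-4-[(Z)-heptadec-10-enyl]-4-(trimethylsilyloxy)cyclopent-2-en-1-one | CCCCCC/C=C\CCCCCCCCC[C@]1(O[Si](C)(C)C)C=CC(=O)C1 | intermediate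
13 | {[(R)-1-[(Z)-heptadec-10-enyl]-4-(methoxymethylidene)cyclopent-2-en-1-yl]oxy}trimethylsilane (E/Z mixture at the enol ether) | CCCCCC/C=C\CCCCCCCCC[C@]1(O[Si](C)(C)C)C=CC(=COC)C1 | intermediate
14 | (R)-1-[(Z)-heptadec-10-enyl]-4-(methoxymethylidene)cyclopent-2-en-1-ol (E/Z mixture at the enol ether) | CCCCCC/C=C\CCCCCCCCC[C@]1(O)C=CC(=COC)C1 | intermediate
15 | (3S,6R)-6-[(Z)-heptadec-10-enyl]-2-methoxy-1-oxaspiro[2.4]hept-4-en-6-ol (epoxide O cis to 6-OH; both C2 epimers) | CCCCCC/C=C\CCCCCCCCC[C@]1(O)C=C[C@@]2(OC2OC)C1 | intermediate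
16 | (1S,4R)-4-[(Z)-heptadec-10-enyl]-1,4-dihydroxycyclopent-2-ene-1-carbaldehyde (cis-diol) | CCCCCC/C=C\CCCCCCCCC[C@]1(O)C=C[C@](O)(C=O)C1 | intermediate
17 | (4R,6S)-4-[(Z)-heptadec-10-enyl]-4,6-dihydroxycyclohex-2-en-1-one | CCCCCC/C=C\CCCCCCCCC[C@]1(O)C=CC(=O)[C@@H](O)C1 | target

## Step count and risk

Total step count: 7. Longest linear sequence: 7 (steps 1–7, starting from 1).

The three steps most likely to fail:

**Step 7 (the proposed ring expansion).** The alkenyl carbon C2 may shift instead of C5, giving the transposed ketol. The C6 centre may epimerise through the enediol. The tertiary allylic alcohol may dehydrate, leading to a 4-alkylcatechol. The aluminium alkoxide may also trigger hydride-transfer or Tishchenko side reactions.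

Fallback (known reaction types only; sets out from 6, comes back at 17): the Grignard reagent 8 made from 6 is added to 1,4-benzoquinone (THF, −78 °C) to give 4-[(Z)-heptadec-10-enyl]-4-hydroxycyclohexa-2,5-dien-1-one F1. An ene-reductase of the Old Yellow Enzyme family (NADPH recycled with glucose dehydrogenase) reduces one of the two enantiotopic C=C bonds to give (R)-4-[(Z)-heptadec-10-enyl]-4-hydroxycyclohex-2-en-1-one F2. LiN(iPr)2 (2.2 equiv) and Me3SiCl give the bis-silylated cross-conjugated dienol ether {[(R)-4-[(Z)-heptadec-10-enyl]-4-(trimethylsilyloxy)cyclohexa-1,5-dien-1-yl]oxy}trimethylsilane F3. Rubottom oxidation with DMDO at −78 °C passes through the silyloxy epoxide F4 (epoxide oxygen cis to the C4 silyloxy group) to (4R,6S)-4-[(Z)-heptadec-10-enyl]-4,6-bis(trimethylsilyloxy)cyclohex-2-en-1-one F5, with the 6-epimer separated. HF·pyridine then frees 17.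

**Step 5 (methoxymethylenation of the base-sensitive enone).** The basic ylide may enolise 12 and expel silanolate, or give low conversion.

Fallback (sets out from 11, silylated in the flask to 12 as in step 5; comes back at 13, which is desilylated to 14 as in step 5): a two-stage Peterson olefination replaces the Wittig reaction. [Methoxy(trimethylsilyl)methyl]lithium F6, made from (methoxymethyl)trimethylsilane and s-BuLi in THF at −78 °C, adds to 12 as a nucleophilic, weakly basic carbanion. This gives the β-hydroxysilane (4R)-4-[(Z)-heptadec-10-enyl]-1-[methoxy(trimethylsilyl)methyl]-4-(trimethylsilyloxy)cyclopent-2-en-1-ol F7, which is isolated and then eliminated with KH (THF, 0 °C) to 13.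

**Step 2 (Z-selective cross-metathesis).** The cross/homo product distribution is statistical, and the Z purity may fall below what step 7's product requires; the E isomer is hard to remove later.

Fallback (sets out from 4, comes back at 6): ozonolysis of 4 (O3, CH2Cl2, −78 °C; then PPh3) passes through the ozonide 3-(9-bromononyl)-1,2,4-trioxolane F8 to 10-bromodecanal F9. 1-Bromoheptane and PPh3 (MeCN, reflux) give heptyltriphenylphosphonium bromide F10, which NaN(SiMe3)2 converts into heptylidenetriphenylphosphorane F11. Salt-free Wittig reaction of F11 with F9 (THF, −78 → 0 °C) gives 6 with Z ≥ 95:5.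

Further compounds
F1 | step 7 | 4-[(Z)-heptadec-10-enyl]-4-hydroxycyclohexa-2,5-dien-1-one | CCCCCC/C=C\CCCCCCCCCC1(O)C=CC(=O)C=C1
F2 | step 7 | (R)-4-[(Z)-heptadec-10-enyl]-4-hydroxycyclohex-2-en-1-one | CCCCCC/C=C\CCCCCCCCC[C@]1(O)C=CC(=O)CC1
F3 | step 7 | {[(R)-4-[(Z)-heptadec-10-enyl]-4-(trimethylsilyloxy)cyclohexa-1,5-dien-1-yl]oxy}trimethylsilane | CCCCCC/C=C\CCCCCCCCC[C@]1(O[Si](C)(C)C)C=CC(O[Si](C)(C)C)=CC1
F4 | step 7 | silyloxy epoxide of F3 (epoxide O cis to the C4 silyloxy group) | CCCCCC/C=C\CCCCCCCCC[C@]1(O[Si](C)(C)C)C=C[C@@]2(O[Si](C)(C)C)O[C@H]2C1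
F5 | step 7 | (4R,6S)-4-[(Z)-heptadec-10-enyl]-4,6-bis(trimethylsilyloxy)cyclohex-2-en-1-one | CCCCCC/C=C\CCCCCCCCC[C@]1(O[Si](C)(C)C)C=CC(=O)[C@@H](O[Si](C)(C)C)C1
F6 | step 5 | [methoxy(trimethylsilyl)methyl]lithium | [Li]C(OC)[Si](C)(C)C
F7 | step 5 | (4R)-4-[(Z)-heptadec-10-enyl]-1-[methoxy(trimethylsilyl)methyl]-4-(trimethylsilyloxy)cyclopent-2-en-1-ol (diastereomer mixture) | CCCCCC/C=C\CCCCCCCCC[C@]1(O[Si](C)(C)C)C=CC(O)(C(OC)[Si](C)(C)C)C1
F8 | step 2 | 3-(9-bromononyl)-1,2,4-trioxolane | BrCCCCCCCCCC1OCOO1
F9 | step 2 | 10-bromodecanal | O=CCCCCCCCCCBr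
F10 | step 2 | heptyltriphenylphosphonium bromide | CCCCCCC[P+](c1ccccc1)(c1ccccc1)c1ccccc1.[Br-]
F11 | step 2 | heptylidenetriphenylphosphorane | CCCCCCC=P(c1ccccc1)(c1ccccc1)c1ccccc1
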